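Ring B is cut at C2'–C3' and C1'–C6'. Its carbons C3'–C6' (two carbonyls, two CMe2) are the four ring carbons of 2,2,4,4-tetramethylcyclobutane-1,3-dione, while C1' and C2' are the carbonyl and α-carbon of an aryl lactone that already carries the methine stereocentre and ties up one ring A oxygen. In one operation the lactone enolate adds to the dione, the strained ring opens, and the new ketone enolate closes onto the lactone, building ring B and freeing the ring A phenol. The precursor is (4R)-5,7-bis(benzyloxy)-8-methyl-4-isobutyl-3,4-dihydrocoumarin, made by copper-catalysed asymmetric conjugate addition; debenzylation and Friedel–Crafts acylation finish the synthesis.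

Key step: step 5

Remark: with ring B drawn as the enol tautomer given, the methine carbon is S in 15, 16 and 18; the same spatial arrangement is 4R in lactone 10 because the priority order changes.
Remark: the lactone oxygen becomes a phenol in step 5 and both ethers fall in step 6, so a regioisomeric bis-ether from step 2 would converge on the same triphenol 16; the route still aims at the single 8-methyl lactone. Compounds 1, 5, 8, 11 and 17 are taken as commercial.

Step 1
Reactants: 1 2-methylphloroglucinol
Product: 3 2,4,6-trihydroxy-3-methylbenzaldehyde, via iminium chloride 2 (not isolated)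
Conditions: POCl3, DMF, EtOAc, 0 °C → rt; then H2O, 60 °C
Reagents that add atoms: N,N-dimethylformamide, CN(C)C=O; water, O
Why: Vilsmeier–Haack formylation of a highly activated arene; the two free ring carbons of 1 are equivalent, so only one aldehyde can form, and hydrolysis of iminium salt 2 releases it.

Step 2
Reactants: 3 2,4,6-trihydroxy-3-methylbenzaldehyde
Product: 4 4,6-bis(benzyloxy)-2-hydroxy-3-methylbenzaldehyde
Conditions: BnBr (2.05 equiv), K2CO3 (2.2 equiv), DMF, 0 °C → rt
Reagents that add atoms: benzyl bromide, BrCc1ccccc1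
Why: Williamson etherification under partial-alkylation control: the unchelated 4-OH should react first, then the chelated 6-OH flanked by H, while the 2-OH, chelated to the formyl group and buttressed by the methyl group, should stay free; a minor regioisomer would be removed by crystallisation.

Step 3
Reactants: 4 4,6-bis(benzyloxy)-2-hydroxy-3-methylbenzaldehyde; 5 ethyl (triphenylphosphoranylidene)acetate
Product: 7 5,7-bis(benzyloxy)-8-methyl-2H-chromen-2-one, via hydroxycinnamate ester 6 (not isolated)
Conditions: PhNEt2, reflux
Reagents that add atoms: none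
Why: Wittig olefination with a stabilised ylide, then thermal E/Z isomerisation and lactonisation with loss of ethanol in the same pot; the only free hydroxyl of 4 is the one beside the methyl group, so the lactone oxygen is fixed next to C8–Me.

Step 4
Reactants: 7 5,7-bis(benzyloxy)-8-methyl-2H-chromen-2-one; 8 isobutylmagnesium bromide
Product: 10 (4R)-5,7-bis(benzyloxy)-8-methyl-4-(2-methylpropyl)-3,4-dihydro-2H-chromen-2-one, via magnesium enolate 9 (not isolated)
Conditions: CuBr·SMe2 (5 mol %), 1-[2-(dicyclohexylphosphino)ferrocenyl]ethyldiphenylphosphine (single enantiomer, 6 mol %), CH2Cl2, −75 °C, slow addition of 8; then aq. HCl, −75 °C → rt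
Reagents that add atoms: none
Why: Copper-catalysed asymmetric conjugate addition of a Grignard reagent to a coumarin: the chiral ferrocenyl diphosphine–CuBr complex should deliver the isobutyl group to one face of C4 and so set the 4R stereocentre (the ligand antipode is chosen accordingly and the sense confirmed on the first batch), and cold protonation of enolate 9 returns the intact aryl lactone.

Step 5
Reactants: 10 (4R)-5,7-bis(benzyloxy)-8-methyl-4-(2-methylpropyl)-3,4-dihydro-2H-chromen-2-one; 11 2,2,4,4-tetramethylcyclobutane-1,3-dione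
Product: 15 2-[(1S)-1-[4,6-bis(benzyloxy)-2-hydroxy-3-methylphenyl]-3-methylbutyl]-3-hydroxy-4,4,6,6-tetramethylcyclohex-2-ene-1,5-dione, via lithium enolate 12 (not isolated), via cyclobutanolate adduct 13 (not isolated), via ring-opened ketone enolate 14 (not isolated)
Conditions: LiN(SiMe3)2 (1.1 equiv), THF, −78 °C; 11 (1.3 equiv), −78 → −20 °C; LiN(SiMe3)2 (1.2 equiv), −20 → 0 °C; then aq. HCl, 0 °C
Reagents that add atoms: none
Why: Proposed new method: lithium enolate 12 should add through C3 to one of the two equivalent, strained carbonyl groups of 11 (forming C2'–C3'), and alkoxide 13 should relieve four-ring strain by retro-Claisen cleavage of either of its two equivalent ring C–C bonds, which unmasks the tetrasubstituted isopropyl-ketone enolate 14. This enolate is held within reach of the aryl lactone carbonyl and should close ring B by a 6-exo-trig Dieckmann acylation that forms C1'–C6' and expels the ring A phenoxide; if proton transfer from the acidic C2'–H comes first, the second charge of amide regenerates the ketone enolate, and the aryl β-keto ester can also shed phenoxide to an acylketene that the same carbon captures, so both paths end in the triketone enolate, the thermodynamic sink. The closest known reaction types are the alkoxide-induced ring opening of 11 to 2,2,4-trimethyl-3-oxopentanoates and the base-induced conversion of dimethylketene into hexamethylcyclohexane-1,3,5-trione; here a carbon nucleophile replaces the alkoxide and a tethered aryl ester replaces the third ketene unit. No stereocentre is created (C3 ends as the sp2 carbon C2'), and the existing one is β to the carbonyl, is never deprotonated and keeps its spatial arrangement (the descriptor changes from R to S only through the priority rules); in the product dianion C2' is sp2, which blocks retro-Michael loss of ring B. The step needs carbon attack on 11 rather than attack by the amide, secured by forming 12 completely with a hindered silylamide before 11 is added at −78 °C, and cyclisation rather than self-condensation, which the crowded C4 substituents and the intramolecular aryl ester favour; the symmetry of 11 removes any regiochemical question in the ring opening.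

Step 6
Reactants: 15 2-[(1S)-1-[4,6-bis(benzyloxy)-2-hydroxy-3-methylphenyl]-3-methylbutyl]-3-hydroxy-4,4,6,6-tetramethylcyclohex-2-ene-1,5-dione
Product: 16 3-hydroxy-4,4,6,6-tetramethyl-2-[(1S)-3-methyl-1-(2,4,6-trihydroxy-3-methylphenyl)butyl]cyclohex-2-ene-1,5-dione
Conditions: H2 (1 atm), 10% Pd/C, EtOAc, rt
Reagents that add atoms: none
Why: Catalytic hydrogenolysis of the two benzyl aryl ethers under neutral conditions, which should leave the tetrasubstituted ring B enol, the arene and the stereocentre untouched.

Step 7
Reactants: 16 3-hydroxy-4,4,6,6-tetramethyl-2-[(1S)-3-methyl-1-(2,4,6-trihydroxy-3-methylphenyl)butyl]cyclohex-2-ene-1,5-dione; 17 3-phenylpropanoyl chloride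
Product: 18 3-hydroxy-4,4,6,6-tetramethyl-2-[(1S)-3-methyl-1-[2,4,6-trihydroxy-3-methyl-5-(3-phenylpropanoyl)phenyl]butyl]cyclohex-2-ene-1,5-dione
Conditions: TiCl4 (3 equiv), CH2Cl2, −10 °C → rt; then ice-cold aq. HCl
Reagents that add atoms: none
Why: Friedel–Crafts acylation: ring A of 16 has one unsubstituted carbon, flanked by two hydroxyl groups, so C-acylation can only occur there, any O-acyl product should rearrange (Fries) under the same conditions, and chelation of TiCl4 by the ring B enol-ketone keeps C2' sp2 and so disfavours ionisation at the stereocentre.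

Compound list
1 | 2-methylphloroglucinol (2-methylbenzene-1,3,5-triol) | Cc1c(O)cc(O)cc1O | starting material
2 | [(2,4,6-trihydroxy-3-methylphenyl)methylidene]dimethyliminium chloride | Cc1c(O)cc(O)c(C=[N+](C)C)c1O.[Cl-] | intermediate (not isolated)
3 | 2,4,6-trihydroxy-3-methylbenzaldehyde | Cc1c(O)cc(O)c(C=O)c1O | intermediate
4 | 4,6-bis(benzyloxy)-2-hydroxy-3-methylbenzaldehyde | Cc1c(OCc2ccccc2)cc(OCc2ccccc2)c(C=O)c1O | intermediate
5 | ethyl (triphenylphosphoranylidene)acetate | CCOC(=O)C=P(c1ccccc1)(c1ccccc1)c1ccccc1 | starting material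
6 | ethyl (2E)-3-[4,6-bis(benzyloxy)-2-hydroxy-3-methylphenyl]prop-2-enoate | Cc1c(OCc2ccccc2)cc(OCc2ccccc2)c(/C=C/C(=O)OCC)c1O | intermediate (not isolated)
7 | 5,7-bis(benzyloxy)-8-methyl-2H-chromen-2-one | Cc1c(OCc2ccccc2)cc(OCc2ccccc2)c2c1OC(=O)C=C2 | intermediate
8 | isobutylmagnesium bromide | CC(C)C[Mg]Br | starting material
9 | bromomagnesium (4R)-5,7-bis(benzyloxy)-8-methyl-4-(2-methylpropyl)-4H-chromen-2-olate | Cc1c(OCc2ccccc2)cc(OCc2ccccc2)c2c1OC(O[Mg]Br)=C[C@H]2CC(C)C | intermediate (not isolated)
10 | (4R)-5,7-bis(benzyloxy)-8-methyl-4-(2-methylpropyl)-3,4-dihydro-2H-chromen-2-one | Cc1c(OCc2ccccc2)cc(OCc2ccccc2)c2c1OC(=O)C[C@H]2CC(C)C | intermediate (key-step precursor)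
11 | 2,2,4,4-tetramethylcyclobutane-1,3-dione | CC1(C)C(=O)C(C)(C)C1=O | starting material
12 | lithium (4R)-5,7-bis(benzyloxy)-8-methyl-4-(2-methylpropyl)-4H-chromen-2-olate | Cc1c(OCc2ccccc2)cc(OCc2ccccc2)c2c1OC(O[Li])=C[C@H]2CC(C)C | intermediate (not isolated)
13 | lithium 1-[(4R)-5,7-bis(benzyloxy)-8-methyl-4-(2-methylpropyl)-2-oxo-3,4-dihydro-2H-chromen-3-yl]-2,2,4,4-tetramethyl-3-oxocyclobutan-1-olate (C3 transient, not defined) | Cc1c(OCc2ccccc2)cc(OCc2ccccc2)c2c1OC(=O)C([C@H]2CC(C)C)C1(O[Li])C(C)(C)C(=O)C1(C)C | intermediate (not isolated)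
14 | lithium 5-[(4R)-5,7-bis(benzyloxy)-8-methyl-4-(2-methylpropyl)-2-oxo-3,4-dihydro-2H-chromen-3-yl]-2,4,4-trimethyl-5-oxopent-2-en-3-olate (C3 transient, not defined) | Cc1c(OCc2ccccc2)cc(OCc2ccccc2)c2c1OC(=O)C([C@H]2CC(C)C)C(=O)C(C)(C)C(O[Li])=C(C)C | intermediate (not isolated)
15 | 2-[(1S)-1-[4,6-bis(benzyloxy)-2-hydroxy-3-methylphenyl]-3-methylbutyl]-3-hydroxy-4,4,6,6-tetramethylcyclohex-2-ene-1,5-dione | Cc1c(OCc2ccccc2)cc(OCc2ccccc2)c([C@H](CC(C)C)C2=C(O)C(C)(C)C(=O)C(C)(C)C2=O)c1O | intermediate (key-step product)
16 | 3-hydroxy-4,4,6,6-tetramethyl-2-[(1S)-3-methyl-1-(2,4,6-trihydroxy-3-methylphenyl)butyl]cyclohex-2-ene-1,5-dione | Cc1c(O)cc(O)c([C@H](CC(C)C)C2=C(O)C(C)(C)C(=O)C(C)(C)C2=O)c1O | intermediate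
17 | 3-phenylpropanoyl chloride | O=C(Cl)CCc1ccccc1 | starting material
18 | 3-hydroxy-4,4,6,6-tetramethyl-2-[(1S)-3-methyl-1-[2,4,6-trihydroxy-3-methyl-5-(3-phenylpropanoyl)phenyl]butyl]cyclohex-2-ene-1,5-dione (CNP0188786.1) | Cc1c(O)c(C(=O)CCc2ccccc2)c(O)c([C@H](CC(C)C)C2=C(O)C(C)(C)C(=O)C(C)(C)C2=O)c1O | target

Total step count: 7
Longest linear sequence: 7 steps (1 → 3 → 4 → 7 → 10 → 15 → 16 → 18)

Steps most likely to fail

1. Step 5 (new method). The sequence may stall after ring opening, because proton transfer from the acidic C2'–H quenches the ketone enolate and leaves an acyclic β-keto lactone. The amide or the enolate may also be used up unproductively, by amide attack on the dione or by self-condensation of the aryl lactone, or O-acylated isomers may accumulate. The fallback uses the known Michael route and sets out from 1. Syncarpic acid F1 (known from exhaustive C-methylation of 2,4,6-trihydroxyacetophenone and acid deacetylation) is condensed with 3-methylbutanal in a Knoevenagel reaction (pyrrolidine or L-proline, CH2Cl2) to give 2,2,4,4-tetramethyl-6-(3-methylbutylidene)cyclohexane-1,3,5-trione F2. An excess of 1, whose two free ring carbons are equivalent, is added to F2 in a Michael reaction (NaH, THF, 0 °C → rt) to give racemic triphenol F3. Preparative HPLC on a chiral stationary phase then separates the S enantiomer, and the route is rejoined at 16.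

2. Step 4. The 1,4-addition may be sluggish because the acceptor is electron-rich and carries a peri benzyloxy group; 1,2-addition at the lactone carbonyl may compete; or facial discrimination by the catalyst may be insufficient. The fallback sets out from 7: a racemic copper-mediated conjugate addition activated by a silyl chloride (8, CuI, Me3SiCl, THF, −40 °C) gives racemic lactone F4, whose enantiomers are separated by preparative supercritical-fluid chromatography on a chiral stationary phase. The 4R enantiomer rejoins the route at 10.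

3. Step 7. The Lewis acid may ionise the benzylic carbon (reversible cleavage of the aryl–methine or methine–ring B bond, eroding enantiomeric purity), cause cyclodehydration between a ring A hydroxyl and the ring B enol, or leave O-acylated material. The fallback installs the acyl group without acid and sets out from 10. Iodination of the only free ring A position (N-iodosuccinimide, MeCN, rt) gives 6-iodo lactone F5. The conditions of step 5 with 11 should convert it into iodo triketone F6, since an aryl iodide is inert to the silylamide and to enolates. Carbonylative Sonogashira coupling with phenylacetylene (PdCl2(PPh3)2, CuI, CO 1 atm, Et3N, THF) gives ynone F7. Hydrogenation (H2, 10% Pd/C, EtOAc) then saturates the alkyne and removes both benzyl groups, arriving at 18.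

Further compounds
F1 | step 5 | syncarpic acid (2,2,4,4-tetramethylcyclohexane-1,3,5-trione) | CC1(C)C(=O)CC(=O)C(C)(C)C1=O
F2 | step 5 | 2,2,4,4-tetramethyl-6-(3-methylbutylidene)cyclohexane-1,3,5-trione | CC(C)CC=C1C(=O)C(C)(C)C(=O)C(C)(C)C1=O
F3 | step 5 | racemic 3-hydroxy-4,4,6,6-tetramethyl-2-[3-methyl-1-(2,4,6-trihydroxy-3-methylphenyl)butyl]cyclohex-2-ene-1,5-dione | Cc1c(O)cc(O)c(C(CC(C)C)C2=C(O)C(C)(C)C(=O)C(C)(C)C2=O)c1O
F4 | step 4 | racemic 5,7-bis(benzyloxy)-8-methyl-4-(2-methylpropyl)-3,4-dihydro-2H-chromen-2-one | Cc1c(OCc2ccccc2)cc(OCc2ccccc2)c2c1OC(=O)CC2CC(C)C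
F5 | step 7 | (4R)-5,7-bis(benzyloxy)-6-iodo-8-methyl-4-(2-methylpropyl)-3,4-dihydro-2H-chromen-2-one | Cc1c(OCc2ccccc2)c(I)c(OCc2ccccc2)c2c1OC(=O)C[C@H]2CC(C)C
F6 | step 7 | 2-[(1S)-1-[4,6-bis(benzyloxy)-2-hydroxy-5-iodo-3-methylphenyl]-3-methylbutyl]-3-hydroxy-4,4,6,6-tetramethylcyclohex-2-ene-1,5-dione | Cc1c(OCc2ccccc2)c(I)c(OCc2ccccc2)c([C@H](CC(C)C)C2=C(O)C(C)(C)C(=O)C(C)(C)C2=O)c1O
F7 | step 7 | 2-[(1S)-1-[4,6-bis(benzyloxy)-2-hydroxy-3-methyl-5-(3-phenylprop-2-ynoyl)phenyl]-3-methylbutyl]-3-hydroxy-4,4,6,6-tetramethylcyclohex-2-ene-1,5-dione | Cc1c(OCc2ccccc2)c(C(=O)C#Cc2ccccc2)c(OCc2ccccc2)c([C@H](CC(C)C)C2=C(O)C(C)(C)C(=O)C(C)(C)C2=O)c1O
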